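Start from Tuesday's run. Beta is its near twin: the same temperature, a smaller charge of Z.

| flask | Z | temperature | remark | time |
|---|---|---|---|---|
| Friday's | 0.26 M | 20 °C | run made earlier |  |
| Tuesday's | 0.58 M | 33 °C | run made earlier |  |
| alpha | 0.39 M | 25 °C |  | 4.0 min |
| beta | 0.39 M | 33 °C |  | 4.0 min |
| eta | 0.39 M | 41 °C |  | 4.0 min |

| run | time / min | L / % | Z / % |
|---|---|---|---|
| Friday's | 0.417 | 87 | 3 |
| Friday's | 1.00 | 83 | 0 |
| Friday's | 2.00 | 76 | 0 |
| Friday's | 3.00 | 64 | 0 |
| Tuesday's | 0.417 | 81 | 0 |
| Tuesday's | 1.00 | 80 | 0 |
| Tuesday's | 2.00 | 80 | 0 |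
| Tuesday's | 3.00 | 82 | 0 |

(each reading ± 1.5 percentage points)

* which of the two there is more of at the end, alpha (L / X)
* which of the two there is more of at the end, beta (L / X)
* which of the two there is more of at the end, eta (L / X)
* amount of L at the end, in percent of the Z charged, alpha
* amount of L at the end, in percent of the Z charged, beta
* amount of L at the end, in percent of the Z charged, eta

Tuesday's L lies between 80 % and 82 % at every reading, with a scatter of 1.5 percentage points, and Z already reads 0 % at the first of them. We therefore take L and X at 33 °C as standing in a fixed proportion, and read the plateau of L as 80.8 %.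

Beta should be this plateau with one small correction. The step Z → L is first order and 2 Z → G second order, so the rate of the second over the first goes with [Z]. While that ratio is small, the share of the charge paid to G (a kinetic-control split, made once while Z lasts) goes with the charge. Our rule, at one fixed temperature, is therefore to scale that share by the charge ratio 0.672, and to rescale L by what remains for L and X together.

The size of the share comes from Friday's run. Its first reading leaves 10.0 % of the charge unseen. L then falls by a fraction 0.0890 min⁻¹ of the charge, and taking that much off for X up to the first reading leaves a reading of 6.29 % for G at 0.26 M. Scaled by charge, and with the split assumed equal at 20 °C and 33 °C, that is 14.0 % on Tuesday and 9.43 % in beta, so we reckon L in beta at 85.1 %. Alpha and eta have no earlier run at their temperatures, so this correction gives them nothing.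

The forecast put L ahead of X in alpha, beta and eta, with L at 60 %, 85 % and 86 % respectively: “At 33 and 41 °C, L should therefore stay near 85%.”

The flasks give L 70.4 %, 81.0 % and 87.7 %, with L ahead of X in each, so beta stands 4.1 points below our reckoning.

    L ⇌ X (K = 0.360, k = 0.00620 s⁻¹, Ea = 87.0 kJ mol⁻¹, ΔH = −63.0 kJ mol⁻¹)
    2 Z → G (k = 0.0230 M⁻¹ s⁻¹, Ea = 64.0 kJ mol⁻¹)
    Z → L (k = 0.190 s⁻¹, Ea = 74.0 kJ mol⁻¹)
    (constants at 25 °C)

In beta, Z → L starts by using Z 12 times as fast as 2 Z → G, and L and X relax by their own step with a half-life of 0.116 min, far shorter than the 4.0 min of the run, and at the end beta holds 4.02 % in G and 15.0 % in X. Dividing that G by 0.672 gives 5.98 % at Tuesday's charge and carries L to 79.3 %, where Tuesday's run without scatter stands at 79.4 % at 3.00 min; the same rule takes alpha's L to 71.5 % at Friday's charge, and the simulated flask at 25 °C and 0.26 M holds, at 3.00 min, 71.7 %.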